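## Retrosynthetic overview (cembrane numbering: C1 ring-fusion CH, C14 lactone O–CH, C13 OAc, C12 CHMe, C8(=C19H2), C7 OH, C3/C4 oxirane)
1. The C3–C4 oxirane comes last, by reagent-controlled epoxidation of the E-alkene. The C13 acetate is placed just before it by site-selective acylation.
2. Key cut C1–C14: the β-carbon of a 2-(acetoxymethyl)enoate is turned into a nucleophile (a 2-carbomethoxyallylindium, a homoenolate equivalent) and attacks the C14 aldehyde carbon. Both carbons are natural electrophiles.
3. That single operation closes the 14-membered carbocycle and sets C1 and C14, and the cis-γ-lactone with its exo-methylene then forms in the same flask. The C13 hydroxyl that steers it comes from proline α-aminoxylation.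
4. The C7–C8 bond is made by a ligand-controlled Nozaki–Hiyama–Kishi coupling. The partners are an east 2-iodoalkene (from (S)-citronellal, which supplies C12) and a west aldehyde (from pent-4-yn-1-ol, allyl bromide and an acrylate).
5. Ring order: carbocycle, then lactone, then oxirane.

Assumption: telescoped sequences without purification of the intermediate count as one step, and methyl 2-(acetoxymethyl)acrylate is bought (otherwise it is one acetylation of commercial methyl 2-(hydroxymethyl)acrylate).

## Route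

Step 1
Reactants: 1 (S)-citronellal [(3S)-3,7-dimethyloct-6-enal]
Product: 2 (6S)-8,8-dimethoxy-2,6-dimethyloct-2-ene
Conditions: HC(OMe)3, p-TsOH·H2O (1 mol %), MeOH, 0 °C to rt
Reagents that add atoms: trimethyl orthoformate, COC(OC)OC
Why: Acid-catalysed acetalisation with an orthoester as water scavenger outruns the carbonyl-ene cyclisation of citronellal at this temperature and masks the aldehyde up to step 9, while the stereocentre (later C12, S) comes from the chiral pool and is not touched.

Step 2
Reactants: 2 (6S)-8,8-dimethoxy-2,6-dimethyloct-2-ene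
Product: 4 (4S)-6,6-dimethoxy-4-methylhexan-1-ol, via acetal aldehyde 3 (not isolated)
Conditions: O3, CH2Cl2–MeOH, −78 °C; then NaBH4, −78 to 0 °C
Reagents that add atoms: ozone, [O-][O+]=O
Why: Ozonolysis with reductive work-up cleaves the only alkene, the acetal is inert, and NaBH4 carries the peroxidic products through aldehyde 3 to the primary alcohol.

Step 3
Reactants: 4 (4S)-6,6-dimethoxy-4-methylhexan-1-ol
Product: 5 (3S)-6-iodo-1,1-dimethoxy-3-methylhexane
Conditions: PPh3, I2, imidazole, CH2Cl2, 0 °C
Reagents that add atoms: iodine, II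
Why: Appel-type iodination displaces the oxyphosphonium ion of the primary alcohol by SN2, and imidazole keeps the medium non-acidic for the acetal.

Step 4
Reactants: 5 (3S)-6-iodo-1,1-dimethoxy-3-methylhexane
Product: 6 (6S)-8,8-dimethoxy-6-methyloct-1-yne
Conditions: LiC≡CH·H2NCH2CH2NH2, DMSO, 10 °C to rt
Reagents that add atoms: lithium acetylide (ethylenediamine complex), [Li]C#C
Why: SN2 alkylation of lithium acetylide in DMSO is clean on an unhindered primary iodide and brings in C8 and C19 in one operation.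

Step 5
Reactants: 6 (6S)-8,8-dimethoxy-6-methyloct-1-yne
Product: 8 (6S)-2-iodo-8,8-dimethoxy-6-methyloct-1-ene, via alkenylalane 7 (not isolated)
Conditions: Ni(dppp)Cl2 (3 mol %), iBu2AlH (1.3 equiv), THF, 0 to 22 °C; then N-iodosuccinimide, 0 °C
Reagents that add atoms: N-iodosuccinimide, O=C1CCC(=O)N1I; diisobutylaluminium hydride, CC(C)C[AlH]CC(C)C (its aluminium group is present only in 7)
Why: Nickel-catalysed α-selective (Markovnikov) hydroalumination puts aluminium on the internal alkyne carbon, and iodinolysis of the C–Al bond gives the 2-iodo-1-alkene, the acetal being untouched by iBu2AlH in THF at this temperature.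

Step 6
Reactants: 9 pent-4-yn-1-ol; 10 allyl bromide
Product: 12 (4E)-4-methylocta-4,7-dien-1-ol, via alkenylalane 11 (not isolated)
Conditions: Me3Al (3 equiv), Cp2ZrCl2 (25 mol %), CH2Cl2, 0 °C to rt; then 10, Pd(PPh3)4 (3 mol %), THF, rt
Reagents that add atoms: trimethylaluminium, C[Al](C)C
Why: Negishi zirconium-catalysed methylalumination is a syn addition that puts methyl on the internal carbon and so fixes the E trisubstituted alkene (later C3=C4), the palladium-catalysed alkenylalane–allyl bromide cross-coupling keeps that geometry, and the hydroxyl is carried as its aluminium alkoxide.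

Step 7
Reactants: 12 (4E)-4-methylocta-4,7-dien-1-ol; 13 methyl 2-(acetoxymethyl)acrylate (3 equiv)
Product: 14 methyl (2E,5E)-2-(acetoxymethyl)-9-hydroxy-6-methylnona-2,5-dienoate
Conditions: second-generation Hoveyda–Grubbs catalyst (5 mol %), 1,4-benzoquinone (10 mol %), CH2Cl2, 40 °C
Reagents that add atoms: none
Why: In this olefin cross-metathesis only the monosubstituted alkene of 12 loads onto ruthenium, the trisubstituted alkene is inert, the electron-poor 1,1-disubstituted partner does not homodimerise, benzoquinone suppresses isomerisation of the skipped diene, and the E/Z ratio is unimportant because the geometry is erased at the allylmetal stage of step 11.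

Step 8
Reactants: 14 methyl (2E,5E)-2-(acetoxymethyl)-9-hydroxy-6-methylnona-2,5-dienoate
Product: 15 methyl (2E,5E)-2-(acetoxymethyl)-6-methyl-9-oxonona-2,5-dienoate
Conditions: TEMPO (10 mol %), PhI(OAc)2, CH2Cl2, rt
Reagents that add atoms: none
Why: Oxoammonium (TEMPO) oxidation stops at the aldehyde and leaves the alkenes, the ester and the allylic acetate alone.

Step 9
Reactants: 8 (6S)-2-iodo-8,8-dimethoxy-6-methyloct-1-ene (1.3 equiv); 15 methyl (2E,5E)-2-(acetoxymethyl)-6-methyl-9-oxonona-2,5-dienoate
Product: 17 methyl (2E,5E,9S,14S)-2-(acetoxymethyl)-9-hydroxy-6,14-dimethyl-10-methylidene-16-oxohexadeca-2,5-dienoate, via acetal alcohol 16 (not isolated)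
Conditions: CrCl2 (3.5 equiv), NiCl2 (1 mol %), valinol-derived oxazoline–sulfonamide ligand (the antipode that directs Re-face attack, 3.8 equiv, recovered), Et3N, THF, rt; crude 16 then 1 M aq HCl–THF, 0 °C to rt
Reagents that add atoms: water, O
Why: In this Nozaki–Hiyama–Kishi coupling zerovalent nickel inserts into the C–I bond, transmetalation gives an alkenyl species of trivalent chromium that adds only to the aldehyde (esters, allylic acetate and acetal are inert), the chiral sulfonamide on chromium steers it to the Re face and so sets 9S (later C7), and dilute acid then unmasks the C16 aldehyde.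

Step 10
Reactants: 17 methyl (2E,5E,9S,14S)-2-(acetoxymethyl)-9-hydroxy-6,14-dimethyl-10-methylidene-16-oxohexadeca-2,5-dienoate
Product: 19 methyl (2E,5E,9S,14S,15R)-2-(acetoxymethyl)-9,15-dihydroxy-6,14-dimethyl-10-methylidene-16-oxohexadeca-2,5-dienoate, via anilinooxy aldehyde 18 (not isolated)
Conditions: L-proline (20 mol %), PhNO (1.1 equiv, slow addition), CHCl3, 4 °C; then MeOH, CuSO4·5H2O (30 mol %), 0 °C; used crude
Reagents that add atoms: nitrosobenzene, O=Nc1ccccc1
Why: In the proline α-aminoxylation (enamine catalysis, O-selective nitroso aldol) the carboxylic acid of L-proline delivers PhN=O to one face of the E-enamine and gives the R α-oxy aldehyde (15R, later C13) under catalyst control whatever the β-methyl centre, and CuSO4 in MeOH then cleaves the weak N–O bond without touching the aldehyde.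

Step 11
Reactants: 19 methyl (2E,5E,9S,14S,15R)-2-(acetoxymethyl)-9,15-dihydroxy-6,14-dimethyl-10-methylidene-16-oxohexadeca-2,5-dienoate
Product: 22 (1S,3E,7S,12S,13R,14R)-7,13-dihydroxycembra-3,8(19),15(17)-trien-16,14-olide, via allylindium 20 (not isolated), via hydroxy ester 21 (not isolated)
Conditions: Pd(PPh3)4 (10 mol %), InI (2.5 equiv), THF–H2O 4:1, rt, 19 added over 12 h (final 1 mM); extractive work-up, then p-TsOH·H2O (10 mol %), CH2Cl2, rt
Reagents that add atoms: indium monoiodide, [In]I (its atoms are present only in 20)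
Why: Proposed new method: zerovalent palladium ionises the activated allylic acetate and InI reduces the π-allyl complex to a 2-(methoxycarbonyl)allylindium, a homoenolate equivalent in which the enoate β-carbon (normally an acceptor) is the nucleophile and which lives long enough in wet THF for slow-addition ring closure onto the aldehyde carbon; trivalent indium is held by the aldehyde oxygen and the free C13 hydroxyl in a five-membered chelate so that attack comes anti to the C12 chain (13,14-syn diol, 14R), the ester-coordinated Z-type allylindium reacts at its γ-carbon through a chair (syn adduct, 1S, hence the cis-lactone, whose five-membered closure is kinetically preferred over the δ-lactone through the C13 hydroxyl), and the closest known reaction types are Pd/InI umpolung allylation of aldehydes with allylic acetates, chelation-controlled indium Barbier addition of 2-(bromomethyl)but-2-enoates to α-hydroxy aldehydes in water, and chromium- or zinc-mediated Barbier macrocyclisations to germacranolide and cembranoid rings.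

Step 12
Reactants: 22 (1S,3E,7S,12S,13R,14R)-7,13-dihydroxycembra-3,8(19),15(17)-trien-16,14-olide
Product: 25 (1S,3E,7S,12S,13R,14R)-13-acetoxy-7-hydroxycembra-3,8(19),15(17)-trien-16,14-olide, via silyl ether 23 (not isolated), via silyl ether acetate 24 (not isolated)
Conditions: Et3SiCl (1.05 equiv), pyridine, CH2Cl2, −40 to −20 °C; then Ac2O, DMAP (cat.), 0 °C to rt; then HF·pyridine, 0 °C
Reagents that add atoms: acetic anhydride, CC(=O)OC(C)=O; chlorotriethylsilane, CC[Si](Cl)(CC)CC (its silyl group is present only in 23 and 24)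
Why: Transient protection works here because the allylic C7 hydroxyl (one CH2 neighbour) is silylated much faster than the C13 hydroxyl flanked by two branched carbons, so DMAP-catalysed acylation can only hit C13, and fluoride then removes the labile triethylsilyl ether without harming acetate, lactone or alkenes.

Step 13
Reactants: 25 (1S,3E,7S,12S,13R,14R)-13-acetoxy-7-hydroxycembra-3,8(19),15(17)-trien-16,14-olide
Product: 26 (1S,3R,4R,7S,12S,13R,14R)-13-acetoxy-3,4-epoxy-7-hydroxycembra-8(19),15(17)-dien-16,14-olide (CNP0230083.1)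
Conditions: D-fructose-derived Shi ketone (30 mol %), KHSO5 (as 2KHSO5·KHSO4·K2SO4), K2CO3, Bu4NHSO4 (cat.), MeCN–CH2(OMe)2 / aq Na2B4O7 buffer, 0 °C
Reagents that add atoms: potassium peroxymonosulfate, [K+].[O-]S(=O)(=O)OO
Why: In the Shi asymmetric epoxidation the chiral dioxirane reacts fastest with the electron-rich E-trisubstituted alkene (the 1,1-disubstituted allylic alkene is a poor substrate for this ketone and the α-methylene lactone is electron-poor), and the spiro transition state of the D-fructose-derived ketone gives R,R-epoxides from E-alkenes, which sets C3 and C4.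

## Compound list
1 | (S)-citronellal, (3S)-3,7-dimethyloct-6-enal | CC(C)=CCC[C@H](C)CC=O | starting material
2 | (6S)-8,8-dimethoxy-2,6-dimethyloct-2-ene | CC(C)=CCC[C@H](C)CC(OC)OC | intermediate
3 | (4S)-6,6-dimethoxy-4-methylhexanal | O=CCC[C@H](C)CC(OC)OC | intermediate
4 | (4S)-6,6-dimethoxy-4-methylhexan-1-ol | OCCC[C@H](C)CC(OC)OC | intermediate
5 | (3S)-6-iodo-1,1-dimethoxy-3-methylhexane | ICCC[C@H](C)CC(OC)OC | intermediate
6 | (6S)-8,8-dimethoxy-6-methyloct-1-yne | C#CCCC[C@H](C)CC(OC)OC | intermediate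
7 | diisobutyl[(6S)-8,8-dimethoxy-6-methyloct-1-en-2-yl]alane | C=C([Al](CC(C)C)CC(C)C)CCC[C@H](C)CC(OC)OC | intermediate
8 | (6S)-2-iodo-8,8-dimethoxy-6-methyloct-1-ene (east fragment) | C=C(I)CCC[C@H](C)CC(OC)OC | intermediate
9 | pent-4-yn-1-ol | C#CCCCO | starting material
10 | allyl bromide | C=CCBr | starting material
11 | (E)-alkenyl(dimethyl)alane from 9, hydroxyl as O–AlMe2, aluminium trans to the chain | C[Al](C)/C=C(C)/CCCO[Al](C)C | intermediate
12 | (4E)-4-methylocta-4,7-dien-1-ol | OCCC/C(C)=C/CC=C | intermediate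
13 | methyl 2-(acetoxymethyl)acrylate | C=C(COC(C)=O)C(=O)OC | starting material
14 | methyl (2E,5E)-2-(acetoxymethyl)-9-hydroxy-6-methylnona-2,5-dienoate | OCCC/C(C)=C/C/C=C(\COC(C)=O)C(=O)OC | intermediate
15 | methyl (2E,5E)-2-(acetoxymethyl)-6-methyl-9-oxonona-2,5-dienoate (west fragment) | O=CCC/C(C)=C/C/C=C(\COC(C)=O)C(=O)OC | intermediate
16 | methyl (2E,5E,9S,14S)-2-(acetoxymethyl)-9-hydroxy-16,16-dimethoxy-6,14-dimethyl-10-methylidenehexadeca-2,5-dienoate | C=C(CCC[C@H](C)CC(OC)OC)[C@@H](O)CC/C(C)=C/C/C=C(\COC(C)=O)C(=O)OC | intermediate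
17 | methyl (2E,5E,9S,14S)-2-(acetoxymethyl)-9-hydroxy-6,14-dimethyl-10-methylidene-16-oxohexadeca-2,5-dienoate | C=C(CCC[C@H](C)CC=O)[C@@H](O)CC/C(C)=C/C/C=C(\COC(C)=O)C(=O)OC | intermediate
18 | (15R)-15-(anilinooxy) derivative of 17 | C=C(CCC[C@H](C)[C@@H](ONc1ccccc1)C=O)[C@@H](O)CC/C(C)=C/C/C=C(\COC(C)=O)C(=O)OC | intermediate
19 | methyl (2E,5E,9S,14S,15R)-2-(acetoxymethyl)-9,15-dihydroxy-6,14-dimethyl-10-methylidene-16-oxohexadeca-2,5-dienoate | C=C(CCC[C@H](C)[C@@H](O)C=O)[C@@H](O)CC/C(C)=C/C/C=C(\COC(C)=O)C(=O)OC | intermediate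
20 | acetato(iodo)allylindium from 19, indium on the former CH2OAc carbon | C=C(CCC[C@H](C)[C@@H](O)C=O)[C@@H](O)CC/C(C)=C/C/C=C(\C[In](I)OC(C)=O)C(=O)OC | intermediate
21 | methyl 2-[(1S,2R,3R,4S,9S,12E)-2,3,9-trihydroxy-4,12-dimethyl-8-methylidenecyclotetradec-12-en-1-yl]prop-2-enoate | C=C1CCC[C@H](C)[C@@H](O)[C@H](O)[C@@H](C/C=C(C)/CC[C@@H]1O)C(=C)C(=O)OC | intermediate
22 | (1S,3E,7S,12S,13R,14R)-7,13-dihydroxycembra-3,8(19),15(17)-trien-16,14-olide (cis-fused α-methylene-γ-lactone on the 14-membered ring) | C=C1CCC[C@H](C)[C@@H](O)[C@@H]2OC(=O)C(=C)[C@@H]2C/C=C(C)/CC[C@@H]1O | intermediate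
23 | 7-O-triethylsilyl ether of 22 | C=C1CCC[C@H](C)[C@@H](O)[C@@H]2OC(=O)C(=C)[C@@H]2C/C=C(C)/CC[C@@H]1O[Si](CC)(CC)CC | intermediate
24 | 13-O-acetyl-7-O-triethylsilyl derivative of 22 | C=C1CCC[C@H](C)[C@@H](OC(C)=O)[C@@H]2OC(=O)C(=C)[C@@H]2C/C=C(C)/CC[C@@H]1O[Si](CC)(CC)CC | intermediate
25 | (1S,3E,7S,12S,13R,14R)-13-acetoxy-7-hydroxycembra-3,8(19),15(17)-trien-16,14-olide | C=C1CCC[C@H](C)[C@@H](OC(C)=O)[C@@H]2OC(=O)C(=C)[C@@H]2C/C=C(C)/CC[C@@H]1O | intermediate
26 | (1S,3R,4R,7S,12S,13R,14R)-13-acetoxy-3,4-epoxy-7-hydroxycembra-8(19),15(17)-dien-16,14-olide | C=C1CCC[C@H](C)[C@@H](OC(C)=O)[C@@H]2OC(=O)C(=C)[C@@H]2C[C@H]2O[C@]2(C)CC[C@@H]1O | target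

## Totals and risks
Total step count: 13. Longest linear sequence: 10 (steps 1–5, then 9–13). The west branch (steps 6–8) runs in parallel.

**Step 11 (ring closure) is the most likely to fail.**
- Risks: the allylindium may be protonated or may oligomerise before the 14-membered ring closes. The free C7 allylic alcohol may be slowly ionised by palladium. The macrocyclic tether may erode the chelate control.
- Fallback, setting out from 12 and 8 and coming back at 22: keep the same reversed-polarity C1–C14 bond but make it between two molecules, and close the ring at C7–C8 instead.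
- Cross-metathesis of 12 with commercial methyl 2-(bromomethyl)acrylate gives methyl (2Z,5E)-2-(bromomethyl)-9-hydroxy-6-methylnona-2,5-dienoate F1.
- Dilute acid turns 8 into (3S)-7-iodo-3-methyloct-7-enal F2. L-proline and nitrosobenzene convert this into (2R,3S)-2-(anilinooxy)-7-iodo-3-methyloct-7-enal F3, and CuSO4 in MeOH then gives (2R,3S)-2-hydroxy-7-iodo-3-methyloct-7-enal F4.
- Indium powder in THF–water joins F1 and F4 under the same chelate control, and tolerates the iodoalkene. The product is methyl (3S,4R,5R,6S)-4,5-dihydroxy-3-[(2E)-6-hydroxy-3-methylhex-2-en-1-yl]-10-iodo-6-methyl-2-methylideneundec-10-enoate F5.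
- Acid closes F5 to (4S,5R)-5-[(1R,2S)-1-hydroxy-6-iodo-2-methylhept-6-en-1-yl]-4-[(2E)-6-hydroxy-3-methylhex-2-en-1-yl]-3-methylideneoxolan-2-one F6.
- TEMPO/PhI(OAc)2 oxidises only the primary alcohol to (4S,5R)-5-[(1R,2S)-1-hydroxy-6-iodo-2-methylhept-6-en-1-yl]-4-[(2E)-3-methyl-6-oxohex-2-en-1-yl]-3-methylideneoxolan-2-one F7.
- A high-dilution CrCl2/NiCl2 ring closure of F7 with the ligand of step 9 gives 22.

**Step 10 (free α-hydroxy aldehyde).**
- Risks: 19 can dimerise, epimerise through the enediol, or be damaged during N–O cleavage at the aldehyde oxidation level.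
- Fallback, setting out from 17 and coming back at 19: go through a stable alcohol and re-oxidise.
- The aminoxylation mixture is quenched with NaBH4 to give methyl (2E,5E,9S,14S,15R)-2-(acetoxymethyl)-15-(anilinooxy)-9,16-dihydroxy-6,14-dimethyl-10-methylidenehexadeca-2,5-dienoate F8.
- CuSO4 in MeOH cleaves the N–O bond to methyl (2E,5E,9S,14S,15R)-2-(acetoxymethyl)-9,15,16-trihydroxy-6,14-dimethyl-10-methylidenehexadeca-2,5-dienoate F9, which can be purified and stored.
- A primary-selective oxoammonium oxidation (TEMPO, N-chlorosuccinimide, buffered two-phase medium), run just before step 11, gives 19.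

**Step 13 (facial selectivity on the macrocycle).**
- Risk: the ring exposes only the outer face of the C3=C4 alkene, and this bias may override the Shi ketone and give the 3S,4S-oxirane.
- Fallback, setting out from 25 and coming back at 26: use that same bias through a halohydrin, which places the oxygen on the opposite face.
- N-bromosuccinimide in aqueous THF attacks the exposed face and water opens the bromonium ion anti at the tertiary carbon. This gives (1S,3S,4R,7S,12S,13R,14R)-13-acetoxy-3-bromo-4,7-dihydroxycembra-8(19),15(17)-dien-16,14-olide F10.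
- K2CO3 in acetone closes the oxirane with inversion at C3 to give 26.

## Further compounds
F1 | step 11 | methyl (2Z,5E)-2-(bromomethyl)-9-hydroxy-6-methylnona-2,5-dienoate | OCCC/C(C)=C/C/C=C(\CBr)C(=O)OC
F2 | step 11 | (3S)-7-iodo-3-methyloct-7-enal | C=C(I)CCC[C@H](C)CC=O
F3 | step 11 | (2R,3S)-2-(anilinooxy)-7-iodo-3-methyloct-7-enal | C=C(I)CCC[C@H](C)[C@@H](ONc1ccccc1)C=O
F4 | step 11 | (2R,3S)-2-hydroxy-7-iodo-3-methyloct-7-enal | C=C(I)CCC[C@H](C)[C@@H](O)C=O
F5 | step 11 | methyl (3S,4R,5R,6S)-4,5-dihydroxy-3-[(2E)-6-hydroxy-3-methylhex-2-en-1-yl]-10-iodo-6-methyl-2-methylideneundec-10-enoate | C=C(I)CCC[C@H](C)[C@@H](O)[C@H](O)[C@@H](C/C=C(C)/CCCO)C(=C)C(=O)OC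
F6 | step 11 | (4S,5R)-5-[(1R,2S)-1-hydroxy-6-iodo-2-methylhept-6-en-1-yl]-4-[(2E)-6-hydroxy-3-methylhex-2-en-1-yl]-3-methylideneoxolan-2-one | C=C(I)CCC[C@H](C)[C@@H](O)[C@@H]1OC(=O)C(=C)[C@@H]1C/C=C(C)/CCCO
F7 | step 11 | (4S,5R)-5-[(1R,2S)-1-hydroxy-6-iodo-2-methylhept-6-en-1-yl]-4-[(2E)-3-methyl-6-oxohex-2-en-1-yl]-3-methylideneoxolan-2-one | C=C(I)CCC[C@H](C)[C@@H](O)[C@@H]1OC(=O)C(=C)[C@@H]1C/C=C(C)/CCC=O
F8 | step 10 | methyl (2E,5E,9S,14S,15R)-2-(acetoxymethyl)-15-(anilinooxy)-9,16-dihydroxy-6,14-dimethyl-10-methylidenehexadeca-2,5-dienoate | C=C(CCC[C@H](C)[C@@H](ONc1ccccc1)CO)[C@@H](O)CC/C(C)=C/C/C=C(\COC(C)=O)C(=O)OC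
F9 | step 10 | methyl (2E,5E,9S,14S,15R)-2-(acetoxymethyl)-9,15,16-trihydroxy-6,14-dimethyl-10-methylidenehexadeca-2,5-dienoate | C=C(CCC[C@H](C)[C@@H](O)CO)[C@@H](O)CC/C(C)=C/C/C=C(\COC(C)=O)C(=O)OC
F10 | step 13 | (1S,3S,4R,7S,12S,13R,14R)-13-acetoxy-3-bromo-4,7-dihydroxycembra-8(19),15(17)-dien-16,14-olide | C=C1CCC[C@H](C)[C@@H](OC(C)=O)[C@@H]2OC(=O)C(=C)[C@@H]2C[C@H](Br)[C@](C)(O)CC[C@@H]1O
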